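Follow one catalyst round the cycle and ask, each time it sits as catalyst intermediate A, which way it leaves.

starting material 0.10 M; second substrate 1.00 equiv; reagent 0.700 equiv; free catalyst 1 mol%

    starting material + free catalyst ⇌ catalyst intermediate A (K1 = 240 M⁻¹, k1 = 8.9 M⁻¹ min⁻¹)
    reagent + catalyst intermediate A → free catalyst + target (k2 = 7.9 M⁻¹ min⁻¹)
    second substrate + free catalyst ⇌ catalyst intermediate B (K3 = 8.2 M⁻¹, k3 = 110 M⁻¹ min⁻¹)
    reagent + catalyst intermediate B → free catalyst + second product (k4 = 4.3 M⁻¹ min⁻¹)
    catalyst intermediate A → spent catalyst (k5 = 0.013 min⁻¹)

* the form that holds most of the catalyst when 30% of the starting material are converted (catalyst intermediate B / spent catalyst / catalyst intermediate A / free catalyst)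
* its share of the catalyst then
* apparent order in second substrate when 30% of the starting material are converted (percent change of the rate of making target for one percent more second substrate charged)

Reagent takes catalyst intermediate A on to target and free catalyst at 33 h⁻¹ with reagent as charged, while the step to spent catalyst runs at 0.78 h⁻¹, which is slower but cannot be undone. With reagent as charged, the odds at this fork give 2.30%. Call this the toll: the chance that one passage through catalyst intermediate A ends in spent catalyst instead of target. Catalyst intermediate A can also fall back to free catalyst, which only brings the same fork round again.

The toll rises as reagent falls, so it has to be summed along the run. The charge holds 70.0 reagent per catalyst. The conversion asked about takes 30.0 turnovers per catalyst and, if target alone used reagent, leaves this fraction of the reagent charge: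

left = 0.571

My sum for the spent share of the catalyst is then:

spent = toll × reagent per catalyst × ln(1/left) = 90.0%

So the form holding most is spent catalyst. Second product uses reagent as well, so my figure sits low. My reckoning stops short of the order, which I expect to be negative, but I put no number on it.

Your forecast names spent catalyst too, at 96.5% (range 90% to 99%), higher than my sum. It gives an order in second substrate of −3.2 (range −7 to −1.5), reasoning of second substrate that “by using up reagent it speeds deactivation”.

The flask gives spent catalyst at 96.8% and an order of −3.2, with the conversion reached at 8.61 h. One percent more on the constants of step 3, forward and back together, changes the rate by −0.055 percent. Back at 2.00 h, the flask holds 18.2% target and 52.2% spent catalyst, with 66.8% of the reagent left, so the toll has risen to 3.40%. Spent catalyst per target formed up to then stands at 2.86%, less than that toll.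

The numbers of this flask were drawn at random within sensible limits; the rest is arithmetic.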